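A small charge of free base, 0.330 M, stands against 0.270 M of protonated nucleophile in this flask, and the question is what that small margin allows.

| flask | electrophile | free base | protonated nucleophile | remark | time |
|---|---|---|---|---|---|
| elm | 0.30 M | 0.22 M | 0.27 M | run made earlier |  |
| ash | 0.30 M | 0.49 M | 0.27 M | run made earlier |  |
| flask | 0.30 M | 0.330 M | 0.270 M |  | 2.5 min |

| run | time / min | electrophile / % | target / % |
|---|---|---|---|
| elm | 0.667 | 81.3 | 16.1 |
| elm | 1.33 | 77.4 | 23.4 |
| elm | 2.00 | 76.2 | 25.8 |
| elm | 2.50 | 76.3 | 26.6 |
| elm | 3.00 | 73.3 | 26.4 |
| ash | 0.667 | 75.4 | 25.5 |
| ash | 1.33 | 69.9 | 30.7 |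
| ash | 2.00 | 64.6 | 36.6 |
| ash | 2.50 | 60.2 | 38.9 |
| ash | 3.00 | 58.0 | 44.6 |

(standard deviation of a reading: 1 percentage point)

* part of the electrophile that has reacted at 2.5 min
* share of free nucleophile in free nucleophile and protonated nucleophile together, at 2.5 min

- the earlier runs do not show how much of nucleophile is bound; that part of a forecast is a guess

1. First instants. This reckoning assumes that free base strips protonated nucleophile one for one, and that each coupling of electrophile with nucleophile sets free one acid. The flask then keeps 0.0600 M of spare base, defined as c(free base) minus c(protonated nucleophile) as charged.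

2. Middle. Each coupling takes spare base, so in this flask it is reckoned to last until 20.0% of the electrophile has reacted. The elm run has a spare base of −0.0500 M, and its target moves from 25.8% to 26.4% late on. The ash run has 0.220 M, and its target moves from 36.6% to 44.6%.

3. End. Past that point, c(target) minus the spare base is acid in excess of the free base charged, and it is reckoned to sit free or on nucleophile. Interpolating the target readings by free base gives this reckoning's own c of 31.6%, so the flask is reckoned to carry 0.0348 M of such acid. That amount is the reckoned sum of c(protonated nucleophile) and c(acid set free).

The forecast gives 34% and 12%, calling the share “poorly constrained, especially if binding differs”. Its c stands above the reckoning here.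

The flask gives 35.6% and 43.5%.

    electrophile + nucleophile ⇌ acid set free + target (K = 1.30, k = 0.0740 L mol⁻¹ s⁻¹)
    nucleophile + acid set free ⇌ protonated nucleophile, settled at all times (K = 70.0 L mol⁻¹)
    acid set free + free base ⇌ salt of the base, settled at all times (K = 40000 L mol⁻¹)
    nucleophile ⇌ dormant form (K = 4.20, k = 0.0630 s⁻¹)

Coupling had made 16.0% target by 0.250 min, with 4.72% of the free base left, and 28.7% by 1.25 min, with 0.259% of this limiting reagent left. At 2.5 min the flask's excess acid is 0.0469 M, and the flask holds 0.0473 M of protonated nucleophile and acid set free together, with 4.449 × 10⁻⁴ M of free base still there, while c(nucleophile) is 0.0222 M and the dormant form holds 0.112 M. In the neighbour flask with 0.20 M of free base, the spare base is −0.0700 M, the same subtraction gives 0.142 M, and that flask holds 0.142 M of protonated nucleophile and acid set free together.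

All runs are simulated with constants of no real substance; scatter was added.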